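**Retrosynthetic overview**

1. Target 24 ⇒ ester 22 (sulfinate elimination, desilylation) ⇒ diol 20 + (S)-2-methylbutanoic acid 21; the C-8 carbinol comes from chelation-controlled reduction of ketone 19.
2. Seven-membered ring: 19 ⇒ α-ketol ring expansion (1,2-shift of the methyl-bearing ring carbon) of the cyclohexanol 1,2-dione 18 ⇒ ketone 13 + acetylide of protected (S)-pent-4-yn-2-ol 15, then alkyne → dione.
3. Ketone 13 ⇒ hydroboration/oxidation of cyclohexene lactone 8, with the exocyclic methylene masked as its PhSH adduct.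
4. cis-Lactone 8 ⇒ hydroxycarbonylation of alkyne 6, then acid-triggered opening of the oxygen bridge by the new carboxyl group with inversion.
5. Alkyne 6 ⇒ aldehyde 5 ⇒ catalytic asymmetric Diels–Alder of 3-methylfuran with an acrylate. Ring order: oxygen-bridged six-membered carbocycle → cis-fused γ-lactone → seven-membered carbocycle.

Convention and assumption (one line): in the fused lactones α is the face of the ring-fusion C–O bond and β the other face; silyl, trifluoroethyl and phenylthio groups are auxiliaries, and the two one-carbon units come from Me3SiCHN2 and CO.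

**Route**

Step 1
Reactants: 1 acryloyl chloride
Product: 2 2,2,2-trifluoroethyl acrylate
Conditions: CF3CH2OH, Et3N, CH2Cl2, 0 °C
Reagents that add atoms: 2,2,2-trifluoroethanol, OCC(F)(F)F
Why: Acylation of the alcohol by the acid chloride gives the activated acrylate needed for a low-temperature furan cycloaddition; no stereocentre is formed.

Step 2
Reactants: 2 2,2,2-trifluoroethyl acrylate; 3 3-methylfuran
Product: 4 endo oxanorbornene trifluoroethyl ester
Conditions: 1-(2-methylphenyl)-3,3-diphenyltetrahydro-1H,3H-pyrrolo[1,2-c][1,3,2]oxazaborole + HN(SO2CF3)2 (10 mol % each; (S)-antipode tried first, the antipode that gives 4 is used), CH2Cl2, −78 °C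
Reagents that add atoms: none
Why: Catalytic enantioselective Diels–Alder reaction in which the boron-bound acrylate adds endo under kinetic control, its ester-bearing carbon bonding to the furan terminus remote from the methyl group ("para"), so that C1, C2 and C4 are set from the face chosen by the catalyst.

Step 3
Reactants: 4 endo oxanorbornene trifluoroethyl ester
Product: 5 endo oxanorbornene aldehyde
Conditions: i-Bu2AlH (1.05 equiv), CH2Cl2, −78 °C; aqueous potassium sodium tartrate
Reagents that add atoms: none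
Why: Partial reduction of the activated ester stops at the aluminium hemiacetal at −78 °C (i-Bu2AlH ester-to-aldehyde reduction), and the cold non-basic work-up leaves the endo α-centre untouched.

Step 4
Reactants: 5 endo oxanorbornene aldehyde
Product: 6 endo oxanorbornene alkyne
Conditions: Me3SiCHN2, n-BuLi, THF, −78 → 0 °C
Reagents that add atoms: (trimethylsilyl)diazomethane, C[Si](C)(C)C=[N+]=[N-]
Why: Colvin homologation (addition, loss of Me3SiOLi and N2, 1,2-hydrogen shift of the alkylidene carbene) turns CHO into C≡CH at low temperature, so the endo centre is not epimerised.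

Step 5
Reactants: 6 endo oxanorbornene alkyne
Product: 8 cis-fused hydroxy methylene lactone, via acrylic acid 7 (not isolated)
Conditions: Pd(OAc)2 (2 mol %), 2-(diphenylphosphino)pyridine (8 mol %), MeSO3H (10 mol %), CO (5 bar), H2O (5 equiv), THF, 45 °C; then 23 °C, 2 h
Reagents that add atoms: carbon monoxide, [C-]#[O+]; water, O
Why: Markovnikov palladium-catalysed hydroxycarbonylation gives the 2-substituted acrylic acid, whose endo carboxyl group then opens the protonated allylic oxygen bridge at C1 from the back (acid-catalysed allylic lactonisation), inverting that carbon, closing the cis-fused γ-lactone and leaving the old bridge oxygen as the allylic 5β-alcohol.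

Step 6
Reactants: 8 cis-fused hydroxy methylene lactone
Product: 10 silyl-protected phenylthiomethyl lactone, via thioether alcohol 9 (not isolated)
Conditions: PhSH, Et3N (10 mol %), CH2Cl2, 0 °C; then t-BuMe2SiOTf, 2,6-lutidine, −40 → 0 °C
Reagents that add atoms: thiophenol, Sc1ccccc1; tert-butyldimethylsilyl trifluoromethanesulfonate, CC(C)(C)[Si](C)(C)OS(=O)(=O)C(F)(F)F
Why: Thia-Michael addition masks the α-methylene lactone against borane, acetylide and RuO4 (the new C-3 centre is destroyed later, so its configuration does not matter), and silylation protects the secondary alcohol.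

Step 7
Reactants: 10 silyl-protected phenylthiomethyl lactone
Product: 12 secondary alcohol, via alkylborane 11 (not isolated)
Conditions: BH3·THF, THF, 0 °C; then 30% H2O2, aqueous NaOAc, 0 °C
Reagents that add atoms: borane–tetrahydrofuran (boron of 11), [BH3-][O+]1CCCC1; hydrogen peroxide, OO
Why: Hydroboration–oxidation places boron on the less substituted alkene carbon (C-7) and adds syn from the β face, anti to the adjacent ring-fusion C–O bond, so hydrogen arrives at C-6 on the β face and fixes the 6α-methyl centre.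

Step 8
Reactants: 12 secondary alcohol
Product: 13 keto lactone
Conditions: Dess–Martin periodinane, CH2Cl2, 0 → 23 °C
Reagents that add atoms: none
Why: Dess–Martin oxidation gives the ketone under non-basic conditions, so the α-methyl centre set in step 7 is kept.

Step 9
Reactants: 14 (S)-pent-4-yn-2-ol
Product: 15 silyl ether of (S)-pent-4-yn-2-ol
Conditions: t-BuMe2SiCl, imidazole, DMF, 23 °C
Reagents that add atoms: tert-butyldimethylsilyl chloride, CC(C)(C)[Si](C)(C)Cl
Why: Silylation protects the secondary alcohol for the acetylide and RuO4 steps; the (S) centre is untouched.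

Step 10
Reactants: 13 keto lactone; 15 silyl ether of (S)-pent-4-yn-2-ol
Product: 17 tertiary propargylic alcohol, via lithium acetylide 16 (not isolated)
Conditions: 15, n-BuLi, THF, −78 °C; LaCl3·2LiCl; then 13, −78 → −40 °C
Reagents that add atoms: none
Why: 1,2-Addition of the acetylide to the ketone occurs by equatorial attack on the β face because the axial C-3a substituent blocks the α (axial) trajectory, giving the axial 7α-hydroxyl and 7β-alkynyl group, while the lanthanum salt suppresses enolisation.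

Step 11
Reactants: 17 tertiary propargylic alcohol
Product: 18 hydroxy 1,2-diketone sulfone
Conditions: RuCl3·xH2O (3 mol %), NaIO4 (7 equiv), MeCN/EtOAc/H2O, 0 °C
Reagents that add atoms: sodium periodate, [Na+].[O-]I(=O)(=O)=O
Why: RuO4 generated in situ oxidises the internal alkyne to the 1,2-diketone and the sulfide to the base-labile but oxidation-proof sulfone, without touching any stereocentre.

Step 12
Reactants: 18 hydroxy 1,2-diketone sulfone
Product: 19 ring-expanded hydroxy diketone
Conditions: Sc(OTf)3 (10 mol %), 4 Å molecular sieves, CH2Cl2, −20 → 23 °C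
Reagents that add atoms: none
Why: Proposed new method: a Sc(OTf)3-catalysed, chelation-controlled α-ketol ring expansion whose acceptor is the proximal carbonyl of a vicinal diketone; scandium binds the C-7 hydroxyl and the adjacent C=O in a syn-periplanar five-membered chelate, the electron-richer methyl-bearing ring carbon (not the acyloxy-bearing C-7a) migrates suprafacially with retention to that carbonyl, the old carbinol carbon becomes the ring ketone, and the new quaternary carbinol is formed with OH on the α face and the acyl chain on the β face; the driving forces are loss of the 1,2-dione dipole repulsion and of the 1,3-diaxial OH/C-3a strain, with the product held as a tridentate chelate; the closest known reactions are Lewis-acid-promoted α-ketol (acyloin) ring expansions of 1-acylcycloalkanols and the ketol-acid alkyl shift of acetolactate-type substrates.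

Step 13
Reactants: 19 ring-expanded hydroxy diketone
Product: 20 trans-diol
Conditions: Zn(BH4)2 (0.6 equiv), Et2O/CH2Cl2, −78 °C
Reagents that add atoms: none
Why: Chelation-controlled reduction: zinc bridges the 7-hydroxyl and the ring carbonyl, which carries two α-oxygen substituents and is therefore the more electrophilic ketone, and hydride attacks C-8 from the α face opposite the β-acyl group to give the 8β-alcohol trans to the 7α-hydroxyl.

Step 14
Reactants: 20 trans-diol; 21 (S)-2-methylbutanoic acid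
Product: 22 (S)-2-methylbutanoate ester
Conditions: N,N'-dicyclohexylcarbodiimide, 4-(dimethylamino)pyridine (10 mol %), CH2Cl2, 0 °C
Reagents that add atoms: none
Why: Steglich esterification acylates the only free secondary alcohol (the tertiary 7-hydroxyl is inert), and the low temperature limits epimerisation of the acid.

Step 15
Reactants: 22 (S)-2-methylbutanoate ester
Product: 24 target CNP0291806.1, via methylene lactone 23 (not isolated)
Conditions: DBU, CH2Cl2, 0 °C; then HF·pyridine, THF, 0 → 23 °C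
Reagents that add atoms: none
Why: E1cB loss of benzenesulfinate regenerates the α-methylene lactone while the β-silyloxy ketone is still protected, and fluoride-mediated desilylation then frees the two secondary alcohols without touching the esters or the α-ketol.

**Compound list**

1 | acryloyl chloride | C=CC(=O)Cl | starting material
2 | 2,2,2-trifluoroethyl acrylate | C=CC(=O)OCC(F)(F)F | intermediate
3 | 3-methylfuran | Cc1ccoc1 | starting material
4 | 2,2,2-trifluoroethyl (1R,2R,4R)-5-methyl-7-oxabicyclo[2.2.1]hept-5-ene-2-carboxylate (2-endo ester) | O=C(OCC(F)(F)F)[C@@H]1C[C@H]2O[C@@H]1C=C2C | intermediate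
5 | (1R,2R,4R)-5-methyl-7-oxabicyclo[2.2.1]hept-5-ene-2-carbaldehyde (2-endo) | O=C[C@@H]1C[C@H]2O[C@@H]1C=C2C | intermediate
6 | (1R,2S,4R)-2-ethynyl-5-methyl-7-oxabicyclo[2.2.1]hept-5-ene (2-endo) | C#C[C@@H]1C[C@H]2O[C@@H]1C=C2C | intermediate
7 | 2-[(1R,2S,4R)-5-methyl-7-oxabicyclo[2.2.1]hept-5-en-2-yl]prop-2-enoic acid (2-endo) | C=C(C(=O)O)[C@@H]1C[C@H]2O[C@@H]1C=C2C | intermediate
8 | (3aS,5R,7aS)-5-hydroxy-6-methyl-3-methylidene-3a,4,5,7a-tetrahydro-1-benzofuran-2(3H)-one (cis-fused, 5β-OH) | C=C1C(=O)O[C@@H]2[C@H]1C[C@@H](O)C(C)=C2 | intermediate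
9 | 5β-hydroxy-6-methyl-3-[(phenylsulfanyl)methyl]-3a,4,5,7a-tetrahydro-1-benzofuran-2(3H)-one (cis-fused, H-3a and H-7a β, C-3 epimers) | c3ccccc3SCC1C(=O)O[C@@H]2[C@H]1C[C@@H](O)C(C)=C2 | intermediate
10 | 5β-[(tert-butyldimethylsilyl)oxy]-6-methyl-3-[(phenylsulfanyl)methyl]-3a,4,5,7a-tetrahydro-1-benzofuran-2(3H)-one (cis-fused, C-3 epimers) | c3ccccc3SCC1C(=O)O[C@@H]2[C@H]1C[C@@H](O[Si](C)(C)C(C)(C)C)C(C)=C2 | intermediate
11 | 7β-boranyl-5β-[(tert-butyldimethylsilyl)oxy]-6α-methyl-3-[(phenylsulfanyl)methyl]hexahydro-1-benzofuran-2(3H)-one (cis-fused) | c3ccccc3SCC1C(=O)O[C@@H]2[C@H]1C[C@@H](O[Si](C)(C)C(C)(C)C)[C@H](C)[C@H]2B | intermediate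
12 | 5β-[(tert-butyldimethylsilyl)oxy]-7β-hydroxy-6α-methyl-3-[(phenylsulfanyl)methyl]hexahydro-1-benzofuran-2(3H)-one (cis-fused) | c3ccccc3SCC1C(=O)O[C@@H]2[C@H]1C[C@@H](O[Si](C)(C)C(C)(C)C)[C@H](C)[C@H]2O | intermediate
13 | 5β-[(tert-butyldimethylsilyl)oxy]-6α-methyl-3-[(phenylsulfanyl)methyl]tetrahydro-1-benzofuran-2,7(3H,7aH)-dione (cis-fused) | c3ccccc3SCC1C(=O)O[C@@H]2[C@H]1C[C@@H](O[Si](C)(C)C(C)(C)C)[C@H](C)C2=O | intermediate
14 | (S)-pent-4-yn-2-ol | C#CC[C@H](C)O | starting material
15 | tert-butyldimethyl{[(2S)-pent-4-yn-2-yl]oxy}silane | C#CC[C@H](C)O[Si](C)(C)C(C)(C)C | intermediate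
16 | {(4S)-4-[(tert-butyldimethylsilyl)oxy]pent-1-yn-1-yl}lithium | [Li]C#CC[C@H](C)O[Si](C)(C)C(C)(C)C | intermediate
17 | 7α-hydroxy-7β-{(4S)-4-[(tert-butyldimethylsilyl)oxy]pent-1-yn-1-yl}-5β-[(tert-butyldimethylsilyl)oxy]-6α-methyl-3-[(phenylsulfanyl)methyl]hexahydro-1-benzofuran-2(3H)-one (cis-fused) | c3ccccc3SCC1C(=O)O[C@@H]2[C@H]1C[C@@H](O[Si](C)(C)C(C)(C)C)[C@H](C)[C@@]2(O)C#CC[C@H](C)O[Si](C)(C)C(C)(C)C | intermediate
18 | (4S)-4-[(tert-butyldimethylsilyl)oxy]-1-{5β-[(tert-butyldimethylsilyl)oxy]-7α-hydroxy-6α-methyl-2-oxo-3-[(phenylsulfonyl)methyl]octahydro-1-benzofuran-7β-yl}pentane-1,2-dione (cis-fused) | O=S(=O)(c3ccccc3)CC1C(=O)O[C@@H]2[C@H]1C[C@@H](O[Si](C)(C)C(C)(C)C)[C@H](C)[C@@]2(O)C(=O)C(=O)C[C@H](C)O[Si](C)(C)C(C)(C)C | intermediate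
19 | 7α-hydroxy-7β-{(3S)-3-[(tert-butyldimethylsilyl)oxy]butanoyl}-5β-[(tert-butyldimethylsilyl)oxy]-6α-methyl-3-[(phenylsulfonyl)methyl]hexahydro-2H-cyclohepta[b]furan-2,8(3H)-dione (cis-fused, H-3a and H-8a β) | O=S(=O)(c3ccccc3)CC1C(=O)O[C@@H]2[C@H]1C[C@@H](O[Si](C)(C)C(C)(C)C)[C@H](C)[C@@](O)(C(=O)C[C@H](C)O[Si](C)(C)C(C)(C)C)C2=O | intermediate
20 | 7α,8β-dihydroxy-7β-{(3S)-3-[(tert-butyldimethylsilyl)oxy]butanoyl}-5β-[(tert-butyldimethylsilyl)oxy]-6α-methyl-3-[(phenylsulfonyl)methyl]octahydro-2H-cyclohepta[b]furan-2-one (cis-fused) | O=S(=O)(c3ccccc3)CC1C(=O)O[C@@H]2[C@H]1C[C@@H](O[Si](C)(C)C(C)(C)C)[C@H](C)[C@@](O)(C(=O)C[C@H](C)O[Si](C)(C)C(C)(C)C)[C@H]2O | intermediate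
21 | (S)-2-methylbutanoic acid | CC[C@H](C)C(=O)O | starting material
22 | 7α-hydroxy-7β-{(3S)-3-[(tert-butyldimethylsilyl)oxy]butanoyl}-5β-[(tert-butyldimethylsilyl)oxy]-6α-methyl-2-oxo-3-[(phenylsulfonyl)methyl]octahydro-2H-cyclohepta[b]furan-8β-yl (2S)-2-methylbutanoate (cis-fused) | O=S(=O)(c3ccccc3)CC1C(=O)O[C@@H]2[C@H]1C[C@@H](O[Si](C)(C)C(C)(C)C)[C@H](C)[C@@](O)(C(=O)C[C@H](C)O[Si](C)(C)C(C)(C)C)[C@H]2OC(=O)[C@@H](C)CC | intermediate
23 | 7α-hydroxy-7β-{(3S)-3-[(tert-butyldimethylsilyl)oxy]butanoyl}-5β-[(tert-butyldimethylsilyl)oxy]-6α-methyl-3-methylidene-2-oxooctahydro-2H-cyclohepta[b]furan-8β-yl (2S)-2-methylbutanoate (cis-fused) | C=C1C(=O)O[C@@H]2[C@H]1C[C@@H](O[Si](C)(C)C(C)(C)C)[C@H](C)[C@@](O)(C(=O)C[C@H](C)O[Si](C)(C)C(C)(C)C)[C@H]2OC(=O)[C@@H](C)CC | intermediate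
24 | (3aS,5R,6S,7S,8S,8aR)-5,7-dihydroxy-7-[(3S)-3-hydroxybutanoyl]-6-methyl-3-methylidene-2-oxooctahydro-2H-cyclohepta[b]furan-8-yl (2S)-2-methylbutanoate (CNP0291806.1) | C=C1C(=O)O[C@@H]2[C@H]1C[C@@H](O)[C@H](C)[C@@](O)(C(=O)C[C@H](C)O)[C@H]2OC(=O)[C@@H](C)CC | target

**Step count**

Total steps: 15. Longest linear sequence: 14 (steps 1–8 and 10–15; step 9 prepares the side-chain fragment).

**Three steps most likely to fail**

Step 5 (hydroxycarbonylation and bridge-opening lactonisation). Palladium hydride chemistry next to a strained, acid-labile allylic ether may give ring-opened or aromatised material before the acrylic acid forms. The fallback sets out from aldehyde 5 and builds the acrylic acid from an enol triflate instead of an alkyne. MeMgBr in THF at −78 °C gives the carbinol 1-(2-endo-5-methyl-7-oxabicyclo[2.2.1]hept-5-en-2-yl)ethanol F1. Dess–Martin periodinane gives the methyl ketone F2. KN(SiMe3)2 and PhN(SO2CF3)2 at −78 °C give the kinetic enol triflate F3. Carbonylation with Pd(PPh3)4, CO, KOAc and water in DMF then gives acrylic acid 7, which is the point of return to the route. Compound 7 is closed to 8 with a catalytic amount of camphorsulfonic acid in CH2Cl2.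

Step 12 (the new α-ketol ring expansion). The six-to-seven equilibrium may not lie far enough on the product side. A later 1,2-acyl shift could scramble the hydroxy diketone. Part of the migration could also involve C-7a. The fallback uses known chemistry and sets out from propargylic alcohol 17. Ph3PAuNTf2 (5 mol %) with 8-methylquinoline N-oxide in 1,2-dichloroethane generates the α-oxo gold carbene next to the carbinol, and the 1,2-alkyl shift gives the ring-expanded 2-acylcycloheptanone F4. Excess dimethyldioxirane in acetone then hydroxylates the enolised β-diketone at C-7 and takes the sulfide to the sulfone, which returns the route at 19. This hydroxylation is not directed, so the C-7 epimer is expected as well and must be separated.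

Step 13 (chemoselective reduction of the ring ketone). The side-chain ketone is less hindered and also has an α-hydroxyl, so it may be reduced in competition. The fallback sets out from 19 and removes the selectivity problem. Excess Zn(BH4)2 reduces both ketones to the triol F5. 2,2-Dimethoxypropane with pyridinium p-toluenesulfonate ties the tertiary 7-hydroxyl and the side-chain carbinol into the five-membered acetonide F6. Esterification of the free 8β-alcohol with 21 (N,N'-dicyclohexylcarbodiimide, 4-(dimethylamino)pyridine) gives the acetonide ester F7. Aqueous acetic acid at 23 °C removes the acetonide to give the diol ester F8. Dess–Martin periodinane oxidises the secondary side-chain carbinol back to the ketone, which returns the route at 22.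

**Further compounds**

F1 | step 5 | 1-(2-endo-5-methyl-7-oxabicyclo[2.2.1]hept-5-en-2-yl)ethanol, ring configuration as in 5, carbinol epimers | CC(O)[C@@H]1C[C@H]2O[C@@H]1C=C2C
F2 | step 5 | 1-[(1R,2R,4R)-5-methyl-7-oxabicyclo[2.2.1]hept-5-en-2-yl]ethanone (2-endo) | CC(=O)[C@@H]1C[C@H]2O[C@@H]1C=C2C
F3 | step 5 | 1-[(1R,2R,4R)-5-methyl-7-oxabicyclo[2.2.1]hept-5-en-2-yl]ethenyl trifluoromethanesulfonate (2-endo) | C=C(OS(=O)(=O)C(F)(F)F)[C@@H]1C[C@H]2O[C@@H]1C=C2C
F4 | step 12 | 7-{(3S)-3-[(tert-butyldimethylsilyl)oxy]butanoyl}-5β-[(tert-butyldimethylsilyl)oxy]-6α-methyl-3-[(phenylsulfanyl)methyl]hexahydro-2H-cyclohepta[b]furan-2,8(3H)-dione (cis-fused, C-7 enolisable) | c3ccccc3SCC1C(=O)O[C@@H]2[C@H]1C[C@@H](O[Si](C)(C)C(C)(C)C)[C@H](C)C(C(=O)C[C@H](C)O[Si](C)(C)C(C)(C)C)C2=O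
F5 | step 13 | 7α,8β-dihydroxy-7β-{(3S)-3-[(tert-butyldimethylsilyl)oxy]-1-hydroxybutyl}-5β-[(tert-butyldimethylsilyl)oxy]-6α-methyl-3-[(phenylsulfonyl)methyl]octahydro-2H-cyclohepta[b]furan-2-one (carbinol epimers in the side chain) | O=S(=O)(c3ccccc3)CC1C(=O)O[C@@H]2[C@H]1C[C@@H](O[Si](C)(C)C(C)(C)C)[C@H](C)[C@@](O)(C(O)C[C@H](C)O[Si](C)(C)C(C)(C)C)[C@H]2O
F6 | step 13 | acetonide of F5 across the 7α-oxygen and the side-chain carbinol oxygen (spiro 2,2-dimethyl-1,3-dioxolane at C-7), 8β-OH free | O=S(=O)(c3ccccc3)CC1C(=O)O[C@@H]2[C@H]1C[C@@H](O[Si](C)(C)C(C)(C)C)[C@H](C)[C@@](OC(C)(C)O4)(C4C[C@H](C)O[Si](C)(C)C(C)(C)C)[C@H]2O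
F7 | step 13 | 8β-(2S)-2-methylbutanoate of acetonide F6 | O=S(=O)(c3ccccc3)CC1C(=O)O[C@@H]2[C@H]1C[C@@H](O[Si](C)(C)C(C)(C)C)[C@H](C)[C@@](OC(C)(C)O4)(C4C[C@H](C)O[Si](C)(C)C(C)(C)C)[C@H]2OC(=O)[C@@H](C)CC
F8 | step 13 | 7α-hydroxy-7β-{(3S)-3-[(tert-butyldimethylsilyl)oxy]-1-hydroxybutyl}-5β-[(tert-butyldimethylsilyl)oxy]-6α-methyl-2-oxo-3-[(phenylsulfonyl)methyl]octahydro-2H-cyclohepta[b]furan-8β-yl (2S)-2-methylbutanoate | O=S(=O)(c3ccccc3)CC1C(=O)O[C@@H]2[C@H]1C[C@@H](O[Si](C)(C)C(C)(C)C)[C@H](C)[C@@](O)(C(O)C[C@H](C)O[Si](C)(C)C(C)(C)C)[C@H]2OC(=O)[C@@H](C)CC
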